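4 questions stand below, on a flask fed with X in portions, and one number of my own, the pairing number, answers the two hard ones.

X 1.7 M (in portions, 3); L 0.0340 M; time 12 d; the portions of X follow each other after 5.0 min, the first at the start

    Q → Z (k1 = 0.0048 min⁻¹)
    X → G (k2 = 0.0060 min⁻¹)
    X + L → X.L (k3 = 0.74 M⁻¹ min⁻¹)
    X + Q → X.Q (k4 = 0.013 M⁻¹ min⁻¹)
    X ⇌ J (K5 = 0.52, k5 = 0.0020 min⁻¹)
    G → Q (k6 = 0.0020 min⁻¹)

- why nothing more happens at 12 d, or that something still does (it is still moving / all of X has reacted / forward and back rates have come level)
- conversion of X at 12 d
- amount of Z at 12 d, in percent of the X charged
- amount of X.Q at 12 d, in percent of the X charged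

- percent here means X units held: one X.Q counts as two
- the reaction counts as stopped when no species that holds the X changes by six tenths of a point or more over the second half of the time
- run time (flask): 12 d

Begin with the main road, X to G to Q to Z, where each step is a first-order decay and a lifetime is one over its constant: 167 min, 500 min and 208 min. On this road every X becomes Z. Now add L, which has a pseudo-first-order lifetime of 0.795 min against the charge of X, shorter than the lifetime of X on the road, so you take its 0.0340 M off as X.L and keep 1.67 M of X units on the road, which is 98.0% of the charge. The portions change nothing worth counting, so you may treat the charge as there from the start.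

Next add J. X and J form a pool of which X is a share of 0.658, and its lifetime stretches to 253 min. This is rough, since the exchange at 0.00585 min⁻¹ is about as fast as the loss to G at 0.0060 min⁻¹. Z does not change, and 12 d holds 68.3 such lifetimes, so my answers are all of X has reacted and a conversion of 100%.

Last add the step from X and Q. Carry 0.164 M⁻¹, the pairing number, the X.Q formed per square of the X units on the road. It is the constant of that step times the overlap of X with Q, and the overlap is a product of plain factors: the share of X in the pool, a factor 0.5 that the integral of a fading source against its own offspring brings, the part of G that passes on within the life of the pool, and the lifetime of Q shortened by the fading of the pool. Taken at full strength, X.Q would hold 53.7%. But each X.Q takes 2 units off the road, so the amount z reaching Z obeys this: z, plus 2 times the pairing number, 0.329 M⁻¹, times z squared, equals the units on the road. That gives 1.20 M, so Z is 70.3% and X.Q is 27.7%.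

The forecast stands a little from this, at 71% Z and 27% X.Q with 100% conversion and the verdict all of X has reacted, its X.Q reached “after trimming for the X that this side reaction itself consumes”. The simulation gives all of X has reacted, conversion 100%, Z 72.1% and X.Q 25.9%.

In this flask, at 0.0779 d, Q went to Z at 0.51 of the rate at which it went to X.Q. In the same flask X had dropped to 1.27% of the charge by 0.600 d, and by 2.40 d the step from Q to Z had 99.6% of its turnover up to the asked time behind it. Carry the same pairing number to the neighbour flask with 1.0 M of X: z becomes 0.771 M, which is 77.1% Z and 19.5% X.Q, and that flask holds 78.3% Z and 18.3% X.Q.

Its constants are invented; the rest is arithmetic.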